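In Thursday's closed flask, [substrate] + [target] + [isomer of the product] stays at 0.40 M, and [reagent] stays 0.0200 M above [substrate]. Substrate is therefore the limiting reagent.

the same everywhere: reagent 0.420 M; free catalyst 2.0 mM; impurity 0.30 mM

| run | substrate | remark | time |
|---|---|---|---|
| Monday's | 0.40 M | one stirred flow tank at steady state, fed with the mixture as stated, mean residence time 20 d |  |
| Sunday's | 0.40 M (fed, over 16.0 d) | all but substrate at the start; substrate goes in evenly over 16.0 d, the run ends at 20 d | 20 d |
| Thursday's | 0.40 M | a closed flask charged with all of it at once and left for 20 d | 20 d |
| Tuesday's | 0.40 M | a single well-mixed tank run continuously and read at steady state, 200 d in it on average |  |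

    free catalyst + impurity → spent catalyst (k1 = 55000 M⁻¹ h⁻¹)
    target + free catalyst ⇌ isomer of the product + free catalyst, rate k2*[free catalyst]*[target] forward; the back reaction follows from the equilibrium constant (k2 = 12 M⁻¹ h⁻¹)
    substrate + reagent ⇌ target (K3 = 8.9 M⁻¹, k3 = 0.077 M⁻¹ h⁻¹)
    substrate + reagent ⇌ isomer of the product (K4 = 7.5 M⁻¹, k4 = 0.011 M⁻¹ h⁻¹)

1. the set-up with the highest amount of target at the outlet or at the end, in percent of the substrate put in ("none" if the first two lie within 2 percentage points) (Monday's / Sunday's / Thursday's / Tuesday's / none)
2. amount of target at the outlet or at the end, in percent of the substrate put in, Monday's
3. amount of target at the outlet or at the end, in percent of the substrate put in, Sunday's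
4. amount of target at the outlet or at the end, in percent of the substrate put in, Thursday's
5. amount of target at the outlet or at the end, in percent of the substrate put in, Tuesday's

- the stated concentrations are those of everything mixed, before any reaction; amounts are the same in each set-up
- the feed brings no volume worth counting
- run time (Sunday's): 20 d

**Now in the flask.** With [free catalyst] held at what remains after the impurity, the impurity has a half-life of 26.7 s. In Thursday's flask the impurity charge is smaller than the catalyst charge, so spent catalyst reaches 0.30 mM and 1.70 mM of free catalyst remains.

**On arrival.** Ask first for the end state. In that end state, target and isomer of the product each stand in equilibrium with substrate and reagent, which gives: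

Target share = 54.3%, target as a part of target plus isomer of the product at equilibrium

Summed constant = 16.4 M⁻¹

[substrate] at equilibrium = 0.121 M

Equilibrium yield of target = 37.9%

Then ask how fast that state is approached. The half-life of substrate going to target, forward rate alone with [reagent] as charged, is 0.893 d. That of target through the isomer step, forward rate alone with the free catalyst that remains, is 1.42 d. Both are far shorter than Thursday's 20 d, so this reckoning puts Thursday's flask under thermodynamic control, at 37.9%.

Monday's tank, Tuesday's tank and Sunday's fed run are expected just under that yield, and no set-up is expected to clear the next by 2 percentage points. Sunday's run holds for 4.00 d after dosing, which is longer than either forward half-life reckoned above.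

**Not to touch.** Leave Thursday's flask shut until its time is up.

The forecast gives 36.2% for Monday's, 37.6% for Sunday's, 37.9% for Thursday's and 37.7% for Tuesday's. Its answer for the best is none, since “the top two lie within 2 points”.

The simulation gives 36.2% for Monday's, 37.8% for Sunday's, 37.9% for Thursday's and 37.7% for Tuesday's, with none as best. In Thursday's flask, the half-life of target through the isomer step, forward rate alone with the catalyst as charged, is 1.2 d, shorter than the 20 d of the run, and target stands at 37.9%. Sunday's flask ends with isomer of the product at 31.6% and target at 37.8%, so target makes 54.5% of the two, beside a target share of 54.3%.

The rate constants are invented; no experiment stands behind them.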